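**Plan** (flavanone numbering: ring A = benzo ring, ring C = pyranone ring, ring B = 2-aryl group)
1. Retrosynthetic cuts: C4–C4a (ring C, the last C–C bond), then O1–C2 (aryl ether), then the C8–CH2 bond to the lavandulyl group, then the Cα–prenyl bond inside the lavandulyl unit.
2. Forward: auxiliary-controlled alkylation gives (S)-lavandulol; its triflate alkylates the C2-lithiated bis-MOM ether of 5-methoxyresorcinol, and deprotection gives a locally symmetric 2-lavandulyl-5-methoxyresorcinol. Mono-silylation and a Mitsunobu etherification attach the O1–C2–C3–C4 chain as a β-aryloxy N,N-dimethylamide; ring C is closed last and two silyl ethers are removed.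
3. Ring-closing event: acid-free electrophilic activation of the amide carbon C4 and attack by C4a. C4a of the phloroglucinol-type ring A is ortho to O1 and to the C5 methoxy oxygen and para to the C7 oxygen, and it is the only ring carbon the O1–C2–C3 tether lets C4 reach through a six-membered transition state.
4. Because both phenols of the resorcinol are equivalent and the tether decides the site, the 5-OMe / 7-OH / 8-lavandulyl pattern needs no regioselective alkylation or methylation of ring A; the closure also spares the two lavandulyl alkenes and the labile C2 ether. The NMe2 activating group leaves in the key step and the TIPS groups in the last step.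
5. Stereochemistry: the lavandulyl centre comes from the (S)-4-benzyloxazolidinone auxiliary; C2 comes from asymmetric transfer hydrogenation to the (R)-carbinol followed by Mitsunobu inversion to (S), and is not touched afterwards.

Key step: step 13

Remark: the sense of hydride delivery in step 11 is taken by analogy with simple aryl alkyl ketones; should the ortho-silyloxy group reverse it, the (S,S)-ligand is used instead.

**Step 1**
Reactants: 1 (S)-4-benzyl-1,3-oxazolidin-2-one; 2 3-methylbut-2-enoyl chloride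
Product: 3 (S)-4-benzyl-3-(3-methylbut-2-enoyl)-1,3-oxazolidin-2-one
Conditions: n-BuLi, THF, −78 °C; then 2, −78 → 0 °C
Reagents that add atoms: none
Why: N-acylation of the lithiated oxazolidinone by the acid chloride is a standard acyl substitution and installs the auxiliary that will control the lavandulyl stereocentre.

**Step 2**
Reactants: 3 (S)-4-benzyl-3-(3-methylbut-2-enoyl)-1,3-oxazolidin-2-one; 4 prenyl bromide (1-bromo-3-methylbut-2-ene)
Product: 6 (S)-4-benzyl-3-[(2S)-5-methyl-2-(prop-1-en-2-yl)hex-4-enoyl]-1,3-oxazolidin-2-one, via sodium dienolate 5 (not isolated)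
Conditions: NaN(SiMe3)2, THF, −78 °C; then 4, −78 → −40 °C; AcOH quench at −78 °C
Reagents that add atoms: none
Why: γ-Deprotonation of the s-cis enoyl imide gives the chelated Z-dienolate, which in this auxiliary-controlled deconjugative alkylation (Evans alkylation) reacts at the α-carbon on the face opposite the benzyl group and so sets the (2S) centre that carries the isopropenyl and prenyl groups.

**Step 3**
Reactants: 6 (S)-4-benzyl-3-[(2S)-5-methyl-2-(prop-1-en-2-yl)hex-4-enoyl]-1,3-oxazolidin-2-one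
Product: 7 (S)-lavandulol [(2S)-5-methyl-2-(prop-1-en-2-yl)hex-4-en-1-ol]
Conditions: LiBH4, H2O (1 equiv), Et2O, 0 °C
Reagents that add atoms: none
Why: Reductive cleavage of the N-acyl oxazolidinone by LiBH4 attacks the exocyclic carbonyl and releases the primary alcohol without touching the α-centre or the alkenes.

**Step 4**
Reactants: 7 (S)-lavandulol
Product: 8 (2S)-5-methyl-2-(prop-1-en-2-yl)hex-4-en-1-yl trifluoromethanesulfonate
Conditions: Tf2O, 2,6-lutidine, CH2Cl2, −78 °C; cold filtration through silica in pentane; used at once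
Reagents that add atoms: trifluoromethanesulfonic anhydride (O=S(=O)(OS(=O)(=O)C(F)(F)F)C(F)(F)F)
Why: O-sulfonylation of the primary alcohol gives a leaving group reactive enough for SN2 substitution at the β-branched carbon, and the stereocentre is not involved.

**Step 5**
Reactants: 9 5-methoxyresorcinol
Product: 10 1-methoxy-3,5-bis(methoxymethoxy)benzene
Conditions: MOMCl, i-Pr2NEt, CH2Cl2, 0 °C → rt
Reagents that add atoms: chloromethyl methyl ether (COCCl)
Why: Williamson-type acetal protection of both phenols provides two ortho-directing groups that flank C2 of the ring.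

**Step 6**
Reactants: 10 1-methoxy-3,5-bis(methoxymethoxy)benzene; 8 (2S)-5-methyl-2-(prop-1-en-2-yl)hex-4-en-1-yl trifluoromethanesulfonate
Product: 12 5-methoxy-1,3-bis(methoxymethoxy)-2-[(2R)-5-methyl-2-(prop-1-en-2-yl)hex-4-en-1-yl]benzene, via aryllithium 11 (not isolated)
Conditions: n-BuLi, THF, 0 °C; then 8 in Et2O, −78 → 0 °C
Reagents that add atoms: none
Why: Directed ortho-metalation takes place at the CH flanked by the two methoxymethoxy groups, and SN2 alkylation of the aryllithium by the primary triflate joins the lavandulyl unit to the future C8 without touching its stereocentre.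

**Step 7**
Reactants: 12 5-methoxy-1,3-bis(methoxymethoxy)-2-[(2R)-5-methyl-2-(prop-1-en-2-yl)hex-4-en-1-yl]benzene
Product: 13 5-methoxy-2-[(2R)-5-methyl-2-(prop-1-en-2-yl)hex-4-en-1-yl]benzene-1,3-diol
Conditions: ZnBr2, n-PrSH, CH2Cl2, 0 °C, 15 min
Reagents that add atoms: none
Why: Lewis-acid-assisted thiolysis of the aryl MOM acetals should be fast enough at 0 °C to free both phenols before the acid-sensitive 1,5-diene can cyclize.

**Step 8**
Reactants: 13 5-methoxy-2-[(2R)-5-methyl-2-(prop-1-en-2-yl)hex-4-en-1-yl]benzene-1,3-diol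
Product: 14 5-methoxy-2-[(2R)-5-methyl-2-(prop-1-en-2-yl)hex-4-en-1-yl]-3-[(triisopropylsilyl)oxy]phenol
Conditions: TIPSCl (1.0 equiv), imidazole, DMF, 0 °C; bis-silyl ether and unreacted diol recycled
Reagents that add atoms: chlorotriisopropylsilane (CC(C)[Si](Cl)(C(C)C)C(C)C)
Why: Silylation of one of the two equivalent phenols is statistical, but the first bulky silyl group hinders the second hydroxyl across the lavandulyl CH2, and either hydroxyl gives the same product.

**Step 9**
Reactants: 15 methyl salicylate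
Product: 16 methyl 2-[(triisopropylsilyl)oxy]benzoate
Conditions: TIPSCl, imidazole, DMF, rt
Reagents that add atoms: chlorotriisopropylsilane (CC(C)[Si](Cl)(C(C)C)C(C)C)
Why: Silyl protection of the phenol masks the future 2'-hydroxyl with a bulky group that later also shields this oxygen from the activated amide.

**Step 10**
Reactants: 16 methyl 2-[(triisopropylsilyl)oxy]benzoate; 17 N,N-dimethylacetamide
Product: 19 N,N-dimethyl-3-oxo-3-{2-[(triisopropylsilyl)oxy]phenyl}propanamide, via lithium amide enolate 18 (not isolated)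
Conditions: LiN(i-Pr)2 (2.2 equiv), 17 (2.2 equiv), THF, −78 °C; then 16, −78 → −20 °C; aq. NH4Cl
Reagents that add atoms: none
Why: Claisen-type acylation of the amide enolate by the aryl ester gives the β-keto amide, the second equivalent of enolate being consumed by deprotonation of the product.

**Step 11**
Reactants: 19 N,N-dimethyl-3-oxo-3-{2-[(triisopropylsilyl)oxy]phenyl}propanamide
Product: 20 (3R)-3-hydroxy-N,N-dimethyl-3-{2-[(triisopropylsilyl)oxy]phenyl}propanamide
Conditions: RuCl[(R,R)-TsDPEN](p-cymene) (1 mol %), HCO2H/Et3N (5:2), EtOAc, 30 °C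
Reagents that add atoms: none
Why: Noyori asymmetric transfer hydrogenation of the aryl ketone delivers hydride to one enantioface under control of the (R,R)-diamine ligand and the aryl–arene CH/π contact, which should set the (R)-carbinol.

**Step 12**
Reactants: 14 5-methoxy-2-[(2R)-5-methyl-2-(prop-1-en-2-yl)hex-4-en-1-yl]-3-[(triisopropylsilyl)oxy]phenol; 20 (3R)-3-hydroxy-N,N-dimethyl-3-{2-[(triisopropylsilyl)oxy]phenyl}propanamide
Product: 21 (3S)-3-{5-methoxy-2-[(2R)-5-methyl-2-(prop-1-en-2-yl)hex-4-en-1-yl]-3-[(triisopropylsilyl)oxy]phenoxy}-N,N-dimethyl-3-{2-[(triisopropylsilyl)oxy]phenyl}propanamide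
Conditions: PPh3, DIAD, toluene, 0 °C → rt
Reagents that add atoms: none
Why: Mitsunobu etherification activates the benzylic alcohol as its oxyphosphonium ion, and SN2 attack of the phenoxide inverts C2 from (R) to the (S) configuration of the target.

**Step 13**
Reactants: 21 (3S)-3-{5-methoxy-2-[(2R)-5-methyl-2-(prop-1-en-2-yl)hex-4-en-1-yl]-3-[(triisopropylsilyl)oxy]phenoxy}-N,N-dimethyl-3-{2-[(triisopropylsilyl)oxy]phenyl}propanamide
Product: 24 (2S)-5-methoxy-8-[(2R)-5-methyl-2-(prop-1-en-2-yl)hex-4-en-1-yl]-7-[(triisopropylsilyl)oxy]-2-{2-[(triisopropylsilyl)oxy]phenyl}-2,3-dihydro-4H-chromen-4-one, via O-triflyliminium triflate 22 (not isolated), via cyclic ketiminium triflate 23 (not isolated)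
Conditions: Tf2O (1.1 equiv), 2,6-di-tert-butyl-4-methylpyridine (1.5 equiv), CH2Cl2, −78 → 0 °C; then aq. NaOAc/AcOH (pH 5), THF, 0 → 40 °C
Reagents that add atoms: water (O)
Why: Tf2O sulfonylates the amide oxygen to the strongly electrophilic O-triflyliminium ion 22 (in equilibrium with its keteniminium ion under the hindered base), C4 of which is attacked by C4a of ring A, the CH that lies ortho to O1 and to the C5 methoxy group and para to the C7 silyloxy group, and loss of triflate and of a proton gives the aryl ketiminium ion 23, which buffered water hydrolyses to the ketone. The closest known reaction type is the intramolecular Vilsmeier–Haack-type acylation, in which a tethered electron-rich arene attacks a tertiary amide activated by triflic anhydride. Ring C closes in a 6-exo-trig mode through the O1–C2–C3 tether. No new stereocentre is formed, and C2 should keep its configuration because the C2–O1 bond is not touched and because the non-nucleophilic base and the pH 5 hydrolysis keep the product as the iminium ion and not as the enamine that could open by retro-oxa-Michael reaction. The step needs regioselectivity for C4a over C6 and chemoselectivity over the two lavandulyl alkenes and the silyl ether oxygens: the tether can reach only C4a, the amide oxygen is by far the most nucleophilic site toward Tf2O, no free strong acid is present, and the bulky TIPS groups shield their oxygens.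

**Step 14**
Reactants: 24 (2S)-5-methoxy-8-[(2R)-5-methyl-2-(prop-1-en-2-yl)hex-4-en-1-yl]-7-[(triisopropylsilyl)oxy]-2-{2-[(triisopropylsilyl)oxy]phenyl}-2,3-dihydro-4H-chromen-4-one
Product: 25 kushenol R
Conditions: Bu4NF, AcOH, THF, 0 °C
Reagents that add atoms: none
Why: Fluoride-mediated desilylation cleaves both aryl silyl ethers, and the acetic acid buffer keeps the medium from becoming basic enough for retro-oxa-Michael opening or epimerization at C2.

**Compound list**
1 | (S)-4-benzyl-1,3-oxazolidin-2-one | O=C1N[C@@H](Cc2ccccc2)CO1 | starting material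
2 | 3-methylbut-2-enoyl chloride | CC(C)=CC(=O)Cl | starting material
3 | (S)-4-benzyl-3-(3-methylbut-2-enoyl)-1,3-oxazolidin-2-one | CC(C)=CC(=O)N1[C@@H](Cc2ccccc2)COC1=O | intermediate
4 | prenyl bromide (1-bromo-3-methylbut-2-ene) | CC(C)=CCBr | starting material
5 | sodium (Z)-dienolate of 3 (isopropenyl group cis to the enolate oxygen) | C=C(C)/C=C(\[O-])N1[C@@H](Cc2ccccc2)COC1=O.[Na+] | intermediate
6 | (S)-4-benzyl-3-[(2S)-5-methyl-2-(prop-1-en-2-yl)hex-4-enoyl]-1,3-oxazolidin-2-one | C=C(C)[C@H](CC=C(C)C)C(=O)N1[C@@H](Cc2ccccc2)COC1=O | intermediate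
7 | (S)-lavandulol, (2S)-5-methyl-2-(prop-1-en-2-yl)hex-4-en-1-ol | C=C(C)[C@H](CC=C(C)C)CO | intermediate
8 | (2S)-5-methyl-2-(prop-1-en-2-yl)hex-4-en-1-yl trifluoromethanesulfonate | C=C(C)[C@H](CC=C(C)C)COS(=O)(=O)C(F)(F)F | intermediate
9 | 5-methoxyresorcinol (5-methoxybenzene-1,3-diol) | COc1cc(O)cc(O)c1 | starting material
10 | 1-methoxy-3,5-bis(methoxymethoxy)benzene | COCOc1cc(OC)cc(OCOC)c1 | intermediate
11 | [4-methoxy-2,6-bis(methoxymethoxy)phenyl]lithium | [Li]c1c(OCOC)cc(OC)cc1OCOC | intermediate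
12 | 5-methoxy-1,3-bis(methoxymethoxy)-2-[(2R)-5-methyl-2-(prop-1-en-2-yl)hex-4-en-1-yl]benzene | C=C(C)[C@H](CC=C(C)C)Cc1c(OCOC)cc(OC)cc1OCOC | intermediate
13 | 5-methoxy-2-[(2R)-5-methyl-2-(prop-1-en-2-yl)hex-4-en-1-yl]benzene-1,3-diol | C=C(C)[C@H](CC=C(C)C)Cc1c(O)cc(OC)cc1O | intermediate
14 | 5-methoxy-2-[(2R)-5-methyl-2-(prop-1-en-2-yl)hex-4-en-1-yl]-3-[(triisopropylsilyl)oxy]phenol | C=C(C)[C@H](CC=C(C)C)Cc1c(O)cc(OC)cc1O[Si](C(C)C)(C(C)C)C(C)C | intermediate
15 | methyl salicylate | COC(=O)c1ccccc1O | starting material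
16 | methyl 2-[(triisopropylsilyl)oxy]benzoate | COC(=O)c1ccccc1O[Si](C(C)C)(C(C)C)C(C)C | intermediate
17 | N,N-dimethylacetamide | CC(=O)N(C)C | starting material
18 | lithium enolate of N,N-dimethylacetamide | C=C(O[Li])N(C)C | intermediate
19 | N,N-dimethyl-3-oxo-3-{2-[(triisopropylsilyl)oxy]phenyl}propanamide | CN(C)C(=O)CC(=O)c1ccccc1O[Si](C(C)C)(C(C)C)C(C)C | intermediate
20 | (3R)-3-hydroxy-N,N-dimethyl-3-{2-[(triisopropylsilyl)oxy]phenyl}propanamide | CN(C)C(=O)C[C@@H](O)c1ccccc1O[Si](C(C)C)(C(C)C)C(C)C | intermediate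
21 | (3S)-3-{5-methoxy-2-[(2R)-5-methyl-2-(prop-1-en-2-yl)hex-4-en-1-yl]-3-[(triisopropylsilyl)oxy]phenoxy}-N,N-dimethyl-3-{2-[(triisopropylsilyl)oxy]phenyl}propanamide | CN(C)C(=O)C[C@H](Oc1cc(OC)cc(O[Si](C(C)C)(C(C)C)C(C)C)c1C[C@@H](CC=C(C)C)C(C)=C)c1ccccc1O[Si](C(C)C)(C(C)C)C(C)C | intermediate
22 | O-triflyliminium triflate of 21 (amide oxygen sulfonylated; C2 still S) | C[N+](C)=C(OS(=O)(=O)C(F)(F)F)C[C@H](Oc1cc(OC)cc(O[Si](C(C)C)(C(C)C)C(C)C)c1C[C@@H](CC=C(C)C)C(C)=C)c1ccccc1O[Si](C(C)C)(C(C)C)C(C)C.[O-]S(=O)(=O)C(F)(F)F | intermediate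
23 | cyclic ketiminium triflate: (2S)-chroman-4-ylidene dimethyliminium salt of 24 (C4=N+Me2 in place of C4=O) | C=C(C)[C@H](CC=C(C)C)Cc1c(O[Si](C(C)C)(C(C)C)C(C)C)cc(OC)c2c1O[C@H](c1ccccc1O[Si](C(C)C)(C(C)C)C(C)C)CC2=[N+](C)C.[O-]S(=O)(=O)C(F)(F)F | intermediate
24 | (2S)-5-methoxy-8-[(2R)-5-methyl-2-(prop-1-en-2-yl)hex-4-en-1-yl]-7-[(triisopropylsilyl)oxy]-2-{2-[(triisopropylsilyl)oxy]phenyl}-2,3-dihydro-4H-chromen-4-one | C=C(C)[C@H](CC=C(C)C)Cc1c(O[Si](C(C)C)(C(C)C)C(C)C)cc(OC)c2c1O[C@H](c1ccccc1O[Si](C(C)C)(C(C)C)C(C)C)CC2=O | intermediate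
25 | kushenol R, (2S)-7-hydroxy-2-(2-hydroxyphenyl)-5-methoxy-8-[(2R)-5-methyl-2-(prop-1-en-2-yl)hex-4-en-1-yl]-2,3-dihydro-4H-chromen-4-one | C=C(C)[C@H](CC=C(C)C)Cc1c(O)cc(OC)c2c1O[C@H](c1ccccc1O)CC2=O | target

**Step count and risks**
Total: 14 steps. Longest linear sequence: 10 steps (steps 1, 2, 3, 4, 6, 7, 8, 12, 13, 14).

The three steps most likely to fail:

Step 13 (key step). What may go wrong: β-elimination of the ring A phenoxide from the activated amide through its enamine or keteniminium forms, competing attack of the ring B silyl ether oxygen on the iminium carbon, or proton-induced cyclization of the lavandulyl 1,5-diene. Fallback with reversed polarity (Parham-type cyclization, nucleophilic aryl carbon and unactivated amide): it sets out from 14. Ortho-selective bromination next to the free hydroxyl (NBS, catalytic i-Pr2NH, CH2Cl2, −78 °C; the other ring CH is shielded by the TIPS ether) should give 2-bromo-3-methoxy-6-[(2R)-5-methyl-2-(prop-1-en-2-yl)hex-4-en-1-yl]-5-[(triisopropylsilyl)oxy]phenol F1. Mitsunobu etherification of F1 with 20 (PPh3, DIAD, toluene) should give the bromo aryl ether amide F2. Bromine–lithium exchange (t-BuLi, 2 equiv, THF, −100 °C) gives the aryllithium F3, which adds to the amide carbonyl to form the lithium hemiaminalate F4. Aqueous NH4Cl then releases the ketone, and the route is rejoined at 24.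

Step 12. What may go wrong: E2 loss of the activated benzylic hydroxyl to the cinnamamide, and partial ionization of the electron-rich benzylic oxyphosphonium ion, which would erode the inversion at C2. Fallback that forms the aryl ketone first and makes the ether bond intramolecularly: it sets out from 12 and 20. Compound 12 is lithiated between the methoxymethoxy and methoxy groups (n-BuLi, TMEDA, THF, 0 °C) to give the aryllithium F5. F5 is added at −78 °C to the lithium alkoxide F6 (from 20 and n-BuLi), and aqueous NH4Cl gives the (R)-β-hydroxy ketone F7. ZnBr2/n-PrSH removes both MOM groups to give the dihydroxy β-hydroxy ketone F8. An intramolecular Mitsunobu reaction (PPh3, DIAD, THF, 0 °C) closes ring C through the hydroxyl ortho to the ketone with inversion at C2 to give the 7-hydroxy flavanone silyl ether F9. Bu4NF/AcOH then gives 25, where the route is rejoined.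

Step 6. What may go wrong: base-induced E2 elimination of the β-branched homoallylic triflate in place of substitution, and partial metalation at the CH between the methoxymethoxy and methoxy groups. Fallback by cross-coupling (Negishi coupling): it sets out from 10 and 7. The aryllithium 11 made from 10 is quenched with I2 to give 2-iodo-5-methoxy-1,3-bis(methoxymethoxy)benzene F10. Alcohol 7 is converted (I2, PPh3, imidazole, CH2Cl2) into (S)-lavandulyl iodide F11 and then (Zn dust, LiCl, THF) into the lavandulylzinc iodide F12. Coupling of F10 with F12 (Pd(OAc)2, SPhos, THF, 50 °C) returns to the route at 12.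

**Further compounds**
F1 | step 13 | 2-bromo-3-methoxy-6-[(2R)-5-methyl-2-(prop-1-en-2-yl)hex-4-en-1-yl]-5-[(triisopropylsilyl)oxy]phenol | C=C(C)[C@H](CC=C(C)C)Cc1c(O)c(Br)c(OC)cc1O[Si](C(C)C)(C(C)C)C(C)C
F2 | step 13 | (3S)-3-{2-bromo-3-methoxy-6-[(2R)-5-methyl-2-(prop-1-en-2-yl)hex-4-en-1-yl]-5-[(triisopropylsilyl)oxy]phenoxy}-N,N-dimethyl-3-{2-[(triisopropylsilyl)oxy]phenyl}propanamide | CN(C)C(=O)C[C@H](Oc1c(Br)c(OC)cc(O[Si](C(C)C)(C(C)C)C(C)C)c1C[C@@H](CC=C(C)C)C(C)=C)c1ccccc1O[Si](C(C)C)(C(C)C)C(C)C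
F3 | step 13 | aryllithium from F2 (lithium in place of bromine) | CN(C)C(=O)C[C@H](Oc1c([Li])c(OC)cc(O[Si](C(C)C)(C(C)C)C(C)C)c1C[C@@H](CC=C(C)C)C(C)=C)c1ccccc1O[Si](C(C)C)(C(C)C)C(C)C
F4 | step 13 | lithium hemiaminalate of 24 (C4 bears OLi and NMe2; both C4 epimers) | C=C(C)[C@H](CC=C(C)C)Cc1c(O[Si](C(C)C)(C(C)C)C(C)C)cc(OC)c2c1O[C@H](c1ccccc1O[Si](C(C)C)(C(C)C)C(C)C)CC2(O[Li])N(C)C
F5 | step 12 | {6-methoxy-2,4-bis(methoxymethoxy)-3-[(2R)-5-methyl-2-(prop-1-en-2-yl)hex-4-en-1-yl]phenyl}lithium | C=C(C)[C@H](CC=C(C)C)Cc1c(OCOC)cc(OC)c([Li])c1OCOC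
F6 | step 12 | lithium alkoxide of 20 | CN(C)C(=O)C[C@@H](O[Li])c1ccccc1O[Si](C(C)C)(C(C)C)C(C)C
F7 | step 12 | (3R)-3-hydroxy-1-{6-methoxy-2,4-bis(methoxymethoxy)-3-[(2R)-5-methyl-2-(prop-1-en-2-yl)hex-4-en-1-yl]phenyl}-3-{2-[(triisopropylsilyl)oxy]phenyl}propan-1-one | C=C(C)[C@H](CC=C(C)C)Cc1c(OCOC)cc(OC)c(C(=O)C[C@@H](O)c2ccccc2O[Si](C(C)C)(C(C)C)C(C)C)c1OCOC
F8 | step 12 | (3R)-1-{2,4-dihydroxy-6-methoxy-3-[(2R)-5-methyl-2-(prop-1-en-2-yl)hex-4-en-1-yl]phenyl}-3-hydroxy-3-{2-[(triisopropylsilyl)oxy]phenyl}propan-1-one | C=C(C)[C@H](CC=C(C)C)Cc1c(O)cc(OC)c(C(=O)C[C@@H](O)c2ccccc2O[Si](C(C)C)(C(C)C)C(C)C)c1O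
F9 | step 12 | (2S)-7-hydroxy-5-methoxy-8-[(2R)-5-methyl-2-(prop-1-en-2-yl)hex-4-en-1-yl]-2-{2-[(triisopropylsilyl)oxy]phenyl}-2,3-dihydro-4H-chromen-4-one | C=C(C)[C@H](CC=C(C)C)Cc1c(O)cc(OC)c2c1O[C@H](c1ccccc1O[Si](C(C)C)(C(C)C)C(C)C)CC2=O
F10 | step 6 | 2-iodo-5-methoxy-1,3-bis(methoxymethoxy)benzene | COCOc1cc(OC)cc(OCOC)c1I
F11 | step 6 | (S)-lavandulyl iodide, (2S)-1-iodo-5-methyl-2-(prop-1-en-2-yl)hex-4-ene | C=C(C)[C@H](CC=C(C)C)CI
F12 | step 6 | [(2S)-5-methyl-2-(prop-1-en-2-yl)hex-4-en-1-yl]zinc iodide | C=C(C)[C@H](CC=C(C)C)C[Zn]I
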